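Amounts first: of the substrate charged, what intermediate A and target do not hold is the remainder x, counted as a fraction of the charge, feed included.

| flask | substrate | partner | remark | time |
|---|---|---|---|---|
| gamma | 0.025 M (fed, over 5.0 h) | 0.10 M | run made earlier |  |
| delta | 0.038 M (fed, over 5.0 h) | 0.10 M | run made earlier |  |
| epsilon | 0.050 M (fed, over 5.0 h) | 0.20 M | run made earlier |  |
| flask | 0.050 M (fed, over 5.0 h) | 0.100 M |  | 50 h |

| run | time / h | intermediate A / % | target / % |
|---|---|---|---|
| gamma | 2.50 | 18.4 | 1.0 |
| gamma | 6.00 | 56.6 | 11.6 |
| gamma | 15.0 | 54.3 | 41.9 |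
| gamma | 40.0 | 17.7 | 81.4 |
| delta | 2.50 | 18.3 | 1.5 |
| delta | 6.00 | 55.9 | 9.5 |
| delta | 15.0 | 59.7 | 35.5 |
| delta | 40.0 | 28.4 | 71.9 |
| epsilon | 2.50 | 25.7 | 4.0 |
| epsilon | 6.00 | 59.5 | 24.7 |
| epsilon | 15.0 | 32.0 | 68.5 |
| epsilon | 40.0 | 3.4 | 96.4 |

(standard deviation of a reading: 0.5 percentage points)

- percentages count the whole charge, also what has not yet gone in

- the best time, 50 h at the latest, for intermediate A
- the amount of intermediate A, in percent of the substrate charged, at that time

Two readings serve. In epsilon from 15.0 h to 40.0 h, with free partner near 0.109 M (each target holding two partners), intermediate A falls with constant 0.825 L mol⁻¹ h⁻¹. In gamma from 6.00 h to 15.0 h, with partner near 0.0728 M, x falls with constant 3.24 L mol⁻¹ h⁻¹.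

The first view: partner stands in both rates, so it divides out. The selectivity factor s, the loss constant over the making constant, reads 0.254. Integrating dA/dx = −1 + sA/x, with the substrate still unfed counted as if present, gives the path A = (x^s − x)/(1 − s), with its top where x = sA. For this flask that means x = 15.9% and A = 62.7%. This estimate has partner at 0.0473 M there, and the mean of that and the charge, with the feed counted at its midpoint, puts my top near 10.2 h.

The second view: substrate becomes A as it arrives, so in this view the flask tops at 5.0 h with 81.9%. That view asks the product of making constant, partner and feed time to be large against one; with the constant as read, this flask offers 1.62.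

The forecast, a reckoning other than mine, stands later and higher than my first view, at 12 h (9.5 h to 15 h) and 64% (60% to 68%), reasoning that “partner runs down and both steps slow”.

The flask gives 64.1% at 10.8 h, so the second view loses. At 5.00 h this flask held 46.6% intermediate A and 32.4% substrate.

    substrate ⇌ intermediate B (K = 0.150, k = 0.480 h⁻¹)
    substrate + partner → intermediate A (k = 6.10 L mol⁻¹ h⁻¹)
    partner + intermediate A → target (k = 0.800 L mol⁻¹ h⁻¹)
    substrate ⇌ dormant form (K = 0.380, k = 0.250 h⁻¹)

At the top of this flask the remainder is substrate, intermediate B and dormant form, together 14.1%. Over A that is 0.220, beside s at 0.254.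

In the neighbour flask with 0.025 M partner, that charge covers 50.0% of the substrate, so the path at x = 50.0% gives 45.4%. Counting the partner its target takes moves x to 54.6% and A to 41.8%. Computed, that neighbour reaches 43.4%, and at 50.0 h its partner, the limiting reagent, stands at 0.175% of its charge.

All runs are calculated for substances that don't exist; noise was put on by code.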